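**Assumption:** the target is numbered O1, C2 (Me), C3 (CHO), C4 (CH2CO2R), C5 (CO2Me), C6, i.e. methyl (2S,3R,4R)-4-{2-[2-(3,4-dihydroxyphenyl)ethoxy]-2-oxoethyl}-3-formyl-2-methyl-3,4-dihydro-2H-pyran-5-carboxylate, with all three ring substituents trans. The antipode of the triazolium precatalyst in step 7 is the one that gives 3R in compound 15; which antipode that is has to be found by experiment.

## Retrosynthetic overview

1. Target 20 ⇐ dibenzyl ether 19 (hydrogenolysis) ⇐ nitromethyl dihydropyran 17 (Nef: CH2NO2 → CHO).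
2. The dihydropyran, the only ring built, is closed after the key step: in acyclic δ-nitro ester 15 the C2 hydroxyl displaces methoxide from a β-methoxyacrylate.
3. Key disconnection C3–C4 (together with the side-chain ester C–O): carbene-catalysed three-component coupling in which the β-carbon of dienal 5 acts as a homoenolate towards the β-carbon of nitroalkene 12, and the acyl unit is passed to alcohol 14.
4. 12 ⇐ ethyl (S)-lactate (C2 from the chiral pool); 5 ⇐ methyl 3-methoxyacrylate + acrolein; 14 ⇐ hydroxytyrosol.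

## Route

**Step 1**
Reactants: 1 methyl (E)-3-methoxyprop-2-enoate
Product: 3 methyl (Z)-2-iodo-3-methoxyprop-2-enoate, via acetoxy iodo adduct 2 (not isolated)
Conditions: NIS, AcOH, CH2Cl2, rt; then Et3N, 0 °C → rt
Reagents that add atoms: N-iodosuccinimide (O=C1CCC(=O)N1I)
Why: Iodo-acetoxylation of the push-pull alkene (I+ at the nucleophilic α-carbon, acetate at the β-carbon) followed by E1cB loss of AcOH gives the α-iodo-β-methoxyacrylate.

**Step 2**
Reactants: 3 methyl (Z)-2-iodo-3-methoxyprop-2-enoate; 4 acrolein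
Product: 5 methyl (2E,3E)-2-(methoxymethylidene)-5-oxopent-3-enoate
Conditions: Pd(OAc)2 (5 mol %), n-Bu4NCl, NaHCO3, DMF, 40 °C
Reagents that add atoms: none
Why: Heck reaction under Jeffery conditions couples the vinyl iodide to the terminal carbon of acrolein and β-hydride elimination gives the (E)-enal; the enol ether and ester are inert.

**Step 3**
Reactants: 6 ethyl (S)-lactate
Product: 7 ethyl (2S)-2-[(tert-butyldimethylsilyl)oxy]propanoate
Conditions: TBSCl, imidazole, DMF, 0 °C → rt
Reagents that add atoms: tert-butyldimethylsilyl chloride (CC(C)(C)[Si](C)(C)Cl)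
Why: Standard O-silylation; the lactate stereocentre (future C2) is not touched.

**Step 4**
Reactants: 7 ethyl (2S)-2-[(tert-butyldimethylsilyl)oxy]propanoate
Product: 8 (2S)-2-[(tert-butyldimethylsilyl)oxy]propanal
Conditions: DIBAL-H, CH2Cl2, −78 °C; Rochelle salt work-up
Reagents that add atoms: none
Why: Partial ester reduction through the stable tetrahedral aluminium hemiacetal at −78 °C gives the α-silyloxy aldehyde without epimerisation.

**Step 5**
Reactants: 8 (2S)-2-[(tert-butyldimethylsilyl)oxy]propanal; 9 nitromethane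
Product: 12 tert-butyldimethyl{[(2S,3E)-4-nitrobut-3-en-2-yl]oxy}silane, via nitro-aldol 10 (not isolated), via nitro-aldol mesylate 11 (not isolated)
Conditions: MeNO2 (excess), Et3N (cat.), 0 °C → rt; then MsCl, Et3N, CH2Cl2, −20 → 0 °C
Reagents that add atoms: none
Why: Henry reaction followed by mesylation and E1cB elimination gives the (E)-nitroalkene; the mild amine base and low temperature keep the silyloxy stereocentre intact.

**Step 6**
Reactants: 13 hydroxytyrosol
Product: 14 2-[3,4-bis(benzyloxy)phenyl]ethan-1-ol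
Conditions: BnBr (2.2 equiv), K2CO3, acetone, reflux
Reagents that add atoms: benzyl bromide (BrCc1ccccc1)
Why: Williamson etherification is selective for the phenoxides because the aliphatic alcohol is not deprotonated by carbonate.

**Step 7 (key step)**
Reactants: 12 tert-butyldimethyl{[(2S,3E)-4-nitrobut-3-en-2-yl]oxy}silane; 5 methyl (2E,3E)-2-(methoxymethylidene)-5-oxopent-3-enoate; 14 2-[3,4-bis(benzyloxy)phenyl]ethan-1-ol
Product: 15 2-[3,4-bis(benzyloxy)phenyl]ethyl (3R,4S,5S)-5-[(tert-butyldimethylsilyl)oxy]-3-[(1E)-1-methoxy-3-methoxy-3-oxoprop-1-en-2-yl]-4-(nitromethyl)hexanoate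
Conditions: chiral bicyclic N-mesityl 1,2,4-triazolium salt (15 mol %), NaOAc (50 mol %), 5 (1.5 equiv), 14 (3 equiv, excess recovered), PhMe/t-AmOH, 4 Å MS, rt
Reagents that add atoms: none
Why: Proposed new method: the carbene adds to the aldehyde of 5 to give a Breslow-type homoenolate whose β-carbon, normally electrophilic, attacks the electrophilic β-carbon of nitroalkene 12; after protonation of the nitronate the acyl azolium is transferred to alcohol 14 with no co-product; the catalyst face selection sets 3R (target C4), a syn-selective approach sets 4S (target C3), and the lactate centre is carried through; the closest known reaction is the carbene-catalysed, enantio- and syn-selective homoenolate addition of enals to nitroalkenes in alcohol solvent giving δ-nitro esters, here extended to a push-pull dienal, a γ-silyloxy nitroalkene and a stoichiometric complex alcohol.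

**Step 8**
Reactants: 15 2-[3,4-bis(benzyloxy)phenyl]ethyl (3R,4S,5S)-5-[(tert-butyldimethylsilyl)oxy]-3-[(1E)-1-methoxy-3-methoxy-3-oxoprop-1-en-2-yl]-4-(nitromethyl)hexanoate
Product: 17 methyl (2S,3S,4R)-4-{2-[2-(3,4-bis(benzyloxy)phenyl)ethoxy]-2-oxoethyl}-2-methyl-3-(nitromethyl)-3,4-dihydro-2H-pyran-5-carboxylate, via desilylated hydroxy ester 16 (not isolated)
Conditions: HF·pyridine, THF, 0 °C → rt; then PPTS (10 mol %), PhMe, 70 °C (MeOH removed)
Reagents that add atoms: none
Why: Acidic desilylation followed by acid-catalysed alkoxy exchange at the β-methoxyacrylate (addition to the protonated vinylogous carbonate, then loss of MeOH) closes the six-membered ring with retention at C2, since only the O–H bond of the alcohol is involved; benzyl ethers, both esters and the nitro group are stable.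

**Step 9**
Reactants: 17 methyl (2S,3S,4R)-4-{2-[2-(3,4-bis(benzyloxy)phenyl)ethoxy]-2-oxoethyl}-2-methyl-3-(nitromethyl)-3,4-dihydro-2H-pyran-5-carboxylate
Product: 19 methyl (2S,3R,4R)-4-{2-[2-(3,4-bis(benzyloxy)phenyl)ethoxy]-2-oxoethyl}-3-formyl-2-methyl-3,4-dihydro-2H-pyran-5-carboxylate, via potassium nitronate 18 (not isolated)
Conditions: KOtBu (1.1 equiv), THF, −40 °C; then aq. TiCl3 (4 equiv), NH4OAc buffer (pH 5–6), 0 °C → rt
Reagents that add atoms: water (O)
Why: Reductive (McMurry-type) Nef reaction: the nitronate is reduced by Ti(III) to the imine, which hydrolyses to the aldehyde at buffered pH, so C3 is not epimerised and the ring is not opened by E1cB (the descriptor at C3 changes from S to R only through CIP priorities).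

**Step 10**
Reactants: 19 methyl (2S,3R,4R)-4-{2-[2-(3,4-bis(benzyloxy)phenyl)ethoxy]-2-oxoethyl}-3-formyl-2-methyl-3,4-dihydro-2H-pyran-5-carboxylate
Product: 20 methyl (2S,3R,4R)-4-{2-[2-(3,4-dihydroxyphenyl)ethoxy]-2-oxoethyl}-3-formyl-2-methyl-3,4-dihydro-2H-pyran-5-carboxylate
Conditions: H2 (1 atm), 10 % Pd/C, EtOAc, rt, stopped at full conversion
Reagents that add atoms: none
Why: Neutral hydrogenolysis of the two aryl benzyl ethers is much faster than reduction of the aliphatic aldehyde or of the trisubstituted push-pull enol ether double bond, so no stereocentre is touched.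

## Compound list

1 | methyl (E)-3-methoxyprop-2-enoate | CO/C=C/C(=O)OC | starting material
2 | methyl 3-acetoxy-2-iodo-3-methoxypropanoate (diastereomer mixture) | COC(OC(C)=O)C(I)C(=O)OC | intermediate
3 | methyl (Z)-2-iodo-3-methoxyprop-2-enoate | CO/C=C(\I)C(=O)OC | intermediate
4 | acrolein | C=CC=O | starting material
5 | methyl (2E,3E)-2-(methoxymethylidene)-5-oxopent-3-enoate | CO/C=C(\C=C\C=O)C(=O)OC | intermediate
6 | ethyl (S)-lactate | C[C@H](O)C(=O)OCC | starting material
7 | ethyl (2S)-2-[(tert-butyldimethylsilyl)oxy]propanoate | C[C@H](O[Si](C)(C)C(C)(C)C)C(=O)OCC | intermediate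
8 | (2S)-2-[(tert-butyldimethylsilyl)oxy]propanal | C[C@H](O[Si](C)(C)C(C)(C)C)C=O | intermediate
9 | nitromethane | C[N+](=O)[O-] | starting material
10 | (3S)-3-[(tert-butyldimethylsilyl)oxy]-1-nitrobutan-2-ol (both C2 epimers) | C[C@H](O[Si](C)(C)C(C)(C)C)C(O)C[N+](=O)[O-] | intermediate
11 | (3S)-3-[(tert-butyldimethylsilyl)oxy]-1-nitrobutan-2-yl methanesulfonate | C[C@H](O[Si](C)(C)C(C)(C)C)C(OS(C)(=O)=O)C[N+](=O)[O-] | intermediate
12 | tert-butyldimethyl{[(2S,3E)-4-nitrobut-3-en-2-yl]oxy}silane | C[C@H](O[Si](C)(C)C(C)(C)C)/C=C/[N+](=O)[O-] | intermediate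
13 | hydroxytyrosol | OCCc1ccc(O)c(O)c1 | starting material
14 | 2-[3,4-bis(benzyloxy)phenyl]ethan-1-ol | OCCc1ccc(OCc2ccccc2)c(OCc2ccccc2)c1 | intermediate
15 | 2-[3,4-bis(benzyloxy)phenyl]ethyl (3R,4S,5S)-5-[(tert-butyldimethylsilyl)oxy]-3-[(1E)-1-methoxy-3-methoxy-3-oxoprop-1-en-2-yl]-4-(nitromethyl)hexanoate | C[C@H](O[Si](C)(C)C(C)(C)C)[C@H](C[N+](=O)[O-])[C@@H](CC(=O)OCCc1ccc(OCc2ccccc2)c(OCc2ccccc2)c1)/C(=C\OC)C(=O)OC | intermediate
16 | 2-[3,4-bis(benzyloxy)phenyl]ethyl (3R,4S,5S)-5-hydroxy-3-[(1E)-1-methoxy-3-methoxy-3-oxoprop-1-en-2-yl]-4-(nitromethyl)hexanoate | C[C@H](O)[C@H](C[N+](=O)[O-])[C@@H](CC(=O)OCCc1ccc(OCc2ccccc2)c(OCc2ccccc2)c1)/C(=C\OC)C(=O)OC | intermediate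
17 | methyl (2S,3S,4R)-4-{2-[2-(3,4-bis(benzyloxy)phenyl)ethoxy]-2-oxoethyl}-2-methyl-3-(nitromethyl)-3,4-dihydro-2H-pyran-5-carboxylate | COC(=O)C1=CO[C@@H](C)[C@H](C[N+](=O)[O-])[C@H]1CC(=O)OCCc1ccc(OCc2ccccc2)c(OCc2ccccc2)c1 | intermediate
18 | potassium nitronate of 17 | COC(=O)C1=CO[C@@H](C)[C@H](C=[N+]([O-])[O-])[C@H]1CC(=O)OCCc1ccc(OCc2ccccc2)c(OCc2ccccc2)c1.[K+] | intermediate
19 | methyl (2S,3R,4R)-4-{2-[2-(3,4-bis(benzyloxy)phenyl)ethoxy]-2-oxoethyl}-3-formyl-2-methyl-3,4-dihydro-2H-pyran-5-carboxylate | COC(=O)C1=CO[C@@H](C)[C@H](C=O)[C@H]1CC(=O)OCCc1ccc(OCc2ccccc2)c(OCc2ccccc2)c1 | intermediate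
20 | methyl (2S,3R,4R)-4-{2-[2-(3,4-dihydroxyphenyl)ethoxy]-2-oxoethyl}-3-formyl-2-methyl-3,4-dihydro-2H-pyran-5-carboxylate | COC(=O)C1=CO[C@@H](C)[C@H](C=O)[C@H]1CC(=O)OCCc1ccc(O)c(O)c1 | target

## Step count and risks

Total steps: 10. Longest linear sequence: 7 (steps 3, 4, 5, 7, 8, 9, 10, from ethyl (S)-lactate).

**Step 7 (most likely to fail).** The dienal is an untested homoenolate precursor. Acyl transfer to a stoichiometric, bulky alcohol may lose to β-protonation or to C-acylation of the nitronate. The silyloxy stereocentre of 12 may also be mismatched with the catalyst. If only the 4-epimer of 15 forms, it is not lost: that carbon becomes the formyl-bearing C3 and can be equilibrated to the all-trans aldehyde 19 after step 9.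
Fallback, setting out from 12 and 5 and returning at 17: run the same carbene-catalysed coupling in allyl alcohol as co-solvent to give allyl δ-nitro ester F1. HF·pyridine gives hydroxy ester F2, which PPTS cyclises as in step 8 to allyl dihydropyran ester F3. Pd(PPh3)4/morpholine then frees acid F4, and EDC/DMAP esterification with 14 gives 17.

**Step 8.** The freed hydroxyl of 16 can also lactonise onto the side-chain ester and expel 14. The plan relies on enol-ether exchange being faster than ester exchange under weak acid.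
Fallback, setting out from 12 and returning at 17: make the O1–C6 bond before the ester exists. Desilylate 12 with HF·pyridine to (2S,3E)-4-nitrobut-3-en-2-ol F5. Exchange it into enal 5 (PPTS, PhMe, removal of MeOH) to give tethered nitroalkene dienal F6. Then run the carbene step intramolecularly: a 6-exo homoenolate Michael addition closes the pyran ring and the acyl unit is transferred to 14, giving 17 directly.

**Step 9.** The one-pot Ti(III) Nef on a primary nitro group can stall at the oxime, over-reduce, or epimerise or open the β-alkoxy aldehyde.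
Fallback, setting out from 17 and returning at 19: split the conversion in two. Reduce the nitro group to aldoxime F7 (SnCl2·2H2O, PhSH, Et3N), isolate it, and cleave the oxime by exchange with glyoxylic acid in buffered aqueous THF to give 19.

## Further compounds

F1 | step 7 | prop-2-en-1-yl (3R,4S,5S)-5-[(tert-butyldimethylsilyl)oxy]-3-[(1E)-1-methoxy-3-methoxy-3-oxoprop-1-en-2-yl]-4-(nitromethyl)hexanoate | C[C@H](O[Si](C)(C)C(C)(C)C)[C@H](C[N+](=O)[O-])[C@@H](CC(=O)OCC=C)/C(=C\OC)C(=O)OC
F2 | step 7 | prop-2-en-1-yl (3R,4S,5S)-5-hydroxy-3-[(1E)-1-methoxy-3-methoxy-3-oxoprop-1-en-2-yl]-4-(nitromethyl)hexanoate | C[C@H](O)[C@H](C[N+](=O)[O-])[C@@H](CC(=O)OCC=C)/C(=C\OC)C(=O)OC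
F3 | step 7 | methyl (2S,3S,4R)-2-methyl-3-(nitromethyl)-4-[2-oxo-2-(prop-2-en-1-yloxy)ethyl]-3,4-dihydro-2H-pyran-5-carboxylate | COC(=O)C1=CO[C@@H](C)[C@H](C[N+](=O)[O-])[C@H]1CC(=O)OCC=C
F4 | step 7 | 2-[(2S,3S,4R)-5-(methoxycarbonyl)-2-methyl-3-(nitromethyl)-3,4-dihydro-2H-pyran-4-yl]acetic acid | COC(=O)C1=CO[C@@H](C)[C@H](C[N+](=O)[O-])[C@H]1CC(=O)O
F5 | step 8 | (2S,3E)-4-nitrobut-3-en-2-ol | C[C@H](O)/C=C/[N+](=O)[O-]
F6 | step 8 | methyl (2E,3E)-2-({[(2S,3E)-4-nitrobut-3-en-2-yl]oxy}methylidene)-5-oxopent-3-enoate | C[C@H](O/C=C(\C=C\C=O)C(=O)OC)/C=C/[N+](=O)[O-]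
F7 | step 9 | methyl (2S,3S,4R)-4-{2-[2-(3,4-bis(benzyloxy)phenyl)ethoxy]-2-oxoethyl}-3-[(hydroxyimino)methyl]-2-methyl-3,4-dihydro-2H-pyran-5-carboxylate | COC(=O)C1=CO[C@@H](C)[C@H](C=NO)[C@H]1CC(=O)OCCc1ccc(OCc2ccccc2)c(OCc2ccccc2)c1
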